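**Retrosynthetic overview**
1. Target 15 ⇐ tris-silyl lactone 14 by global desilylation.
2. 14 ⇐ arylidene furanone 12: reductive oxygenation at C2 gives hemiketal 13, then a 1,2-shift of the benzyl group from C2 to C3 turns the furan-3-one into the 3-hydroxy-2-oxo lactone and sets C3.
3. 12 ⇐ enone 8 + aldehyde 6 by a syn-selective asymmetric Mukaiyama aldol (C4–C7' bond, C4 and C7' stereocentres).
4. 8 ⇐ oxolan-3-one 7 + aldehyde 6 (C2=C7 by condensation); 6 ⇐ catechol 1 via guaiacol 2 and vanillin 5 (MeI, glyoxylic acid 3).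
5. Rings: none is built. Both arenes come from catechol and the oxolane from 7; step 8 changes its oxidation pattern, not its size.

Locants: oxolane O1, C2–C5; C7 is the benzylic CH2 carbon, C7' the carbinol carbon. Ar = 3-methoxy-4-(triisopropylsilyloxy)phenyl throughout.

Assumption: the B-n-butyl oxazaborolidinone of N-tosyl-(S)-tryptophan directs the enol silane to the re face of aryl aldehydes; if the sense proves opposite, the (R)-tryptophan-derived antipode is used and nothing else changes.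

**Route**

Step 1
Reactants: 1 catechol
Product: 2 guaiacol (2-methoxyphenol)
Conditions: MeI (1.0 equiv), K2CO3 (1.0 equiv), acetone, 56 °C; base extraction, distillation
Reagents that add atoms: iodomethane CI
Why: Williamson O-methylation with one equivalent of MeI stops largely at the mono-ether, and the neutral dimethyl ether and unreacted catechol are removed by extraction.

Step 2
Reactants: 2 guaiacol; 3 glyoxylic acid
Product: 5 vanillin (4-hydroxy-3-methoxybenzaldehyde), via 4-hydroxy-3-methoxymandelic acid 4 (not isolated)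
Conditions: aq NaOH (3 equiv), 25 °C; then CuSO4 (5 mol %), O2, 95 °C; then HCl
Reagents that add atoms: none
Why: Electrophilic aromatic hydroxyalkylation of the phenolate by glyoxylate goes para to the free OH, and copper-catalysed aerobic oxidative decarboxylation of the mandelate gives the aldehyde (the guaiacol–glyoxylic acid vanillin process).

Step 3
Reactants: 5 vanillin
Product: 6 3-methoxy-4-(triisopropylsilyloxy)benzaldehyde
Conditions: i-Pr3SiCl, imidazole, DMF, 23 °C
Reagents that add atoms: triisopropylsilyl chloride CC(C)[Si](Cl)(C(C)C)C(C)C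
Why: Imidazole-promoted silylation of the phenol gives an aryl silyl ether that tolerates the amine, Lewis-acid, radical and alkoxide conditions used later.

Step 4
Reactants: 7 oxolan-3-one (2 equiv); 6 3-methoxy-4-(triisopropylsilyloxy)benzaldehyde
Product: 8 (2Z)-2-(Ar-methylidene)oxolan-3-one
Conditions: pyrrolidine (20 mol %), AcOH (20 mol %), toluene, 4 Å MS, 23–40 °C
Reagents that add atoms: none
Why: Amine-catalysed aldol condensation in which the enamine forms toward the oxygen-bearing C2 (as with other α-alkoxy ketones) and dehydration gives the more stable Z (aurone-type) enone, excess 7 suppressing double condensation.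

Step 5
Reactants: 8 (2Z)-2-(Ar-methylidene)oxolan-3-one
Product: 9 (2Z)-2-(Ar-methylidene)-3-(trimethylsilyloxy)-2,5-dihydrofuran
Conditions: Me3SiOTf, Et3N, CH2Cl2, 0 °C; pentane work-up, used crude
Reagents that add atoms: trimethylsilyl trifluoromethanesulfonate C[Si](C)(C)OS(=O)(=O)C(F)(F)F
Why: Soft enolisation with silyl triflate and amine can only occur at C4 because C2 is sp2, giving the 2-silyloxy diene.

Step 6
Reactants: 9 silyl dienol ether (1.3 equiv); 6 3-methoxy-4-(triisopropylsilyloxy)benzaldehyde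
Product: 11 (2Z,4R)-4-[(R)-hydroxy(Ar)methyl]-2-(Ar-methylidene)oxolan-3-one, via aldol trimethylsilyl ether 10 (not isolated)
Conditions: B-n-butyl oxazaborolidinone of N-tosyl-(S)-tryptophan (20 mol %), EtCN, −78 °C; then 1 M HCl, THF, 0 °C
Reagents that add atoms: none
Why: Catalytic enantioselective Mukaiyama aldol through an open transition state, which gives syn adducts from cyclic enol silanes: attack on the re face of the boron-bound aldehyde sets C7' as R and the syn topology sets C4 as R.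

Step 7
Reactants: 11 syn aldol
Product: 12 (2Z,4R)-4-[(R)-(tert-butyldimethylsilyloxy)(Ar)methyl]-2-(Ar-methylidene)oxolan-3-one
Conditions: t-BuMe2SiOTf, 2,6-lutidine, CH2Cl2, −78 °C
Reagents that add atoms: tert-butyldimethylsilyl trifluoromethanesulfonate CC(C)(C)[Si](C)(C)OS(=O)(=O)C(F)(F)F
Why: Low-temperature silylation of the secondary alcohol is faster than ketone enolisation and blocks retro-aldol and lactone isomerisation in the next step.

Step 8
Reactants: 12 silylated aldol enone
Product: 14 (3S,4R)-4-[(R)-(tert-butyldimethylsilyloxy)(Ar)methyl]-3-hydroxy-3-(Ar-methyl)oxolan-2-one, via hemiketal 13 (not isolated)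
Conditions: Mn(dpm)3 (10 mol %; dpm = 2,2,6,6-tetramethylheptane-3,5-dionate), PhSiH3 (2 equiv), O2 (1 atm), i-PrOH/CH2Cl2, 0 °C; then Mg(Ot-Bu)2 (30 mol %), THF, 0 → 23 °C
Reagents that add atoms: dioxygen O=O
Why: Proposed new method: the manganese hydride formed from Mn(dpm)3 and PhSiH3 transfers a hydrogen atom to the benzylidene carbon C7, the captodative C2 radical (α-oxygen, α-keto) is trapped by O2 and the metal peroxide is reduced by silane to hemiketal 13 (its C2 epimers interconvert through the open 1,2-diketone), whose magnesium alkoxide chelates the C3 ketone and undergoes a suprafacial 1,2-benzyl shift from C2 to C3 on the face anti to the C4 side chain, creating the lactone carbonyl, the C3–C7 bond and the 3S centre (OH cis, benzyl trans to the side chain); the closest known reactions are the Mukaiyama-type reductive α-oxygenation of enones with Mn(dpm)3/PhSiH3/O2 and the alkoxide-mediated benzilic ester (α-ketol) rearrangement of 1,2-diketone hemiketals, which have not been merged or applied to 2-arylidene-furan-3-ones.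

Step 9
Reactants: 14 tris-silyl lactone
Product: 15 (3S,4R)-3-hydroxy-4-[(R)-hydroxy(4-hydroxy-3-methoxyphenyl)methyl]-3-[(4-hydroxy-3-methoxyphenyl)methyl]oxolan-2-one (target)
Conditions: n-Bu4NF (4 equiv), AcOH (4 equiv), THF, 0 → 23 °C
Reagents that add atoms: none
Why: Acetic-acid-buffered fluoride desilylation removes the two aryl silyl ethers and the benzylic silyl ether without forming free alkoxide that could translactonise or eliminate to a quinone methide.

**Compound list**
1 | catechol (benzene-1,2-diol) | Oc1ccccc1O | starting material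
2 | guaiacol (2-methoxyphenol) | COc1ccccc1O | intermediate
3 | glyoxylic acid (used as monohydrate) | O=CC(=O)O | starting material
4 | 4-hydroxy-3-methoxymandelic acid (racemic, not isolated) | COc1cc(C(O)C(=O)O)ccc1O | intermediate
5 | vanillin (4-hydroxy-3-methoxybenzaldehyde) | COc1cc(C=O)ccc1O | intermediate
6 | 3-methoxy-4-(triisopropylsilyloxy)benzaldehyde | COc1cc(C=O)ccc1O[Si](C(C)C)(C(C)C)C(C)C | intermediate
7 | oxolan-3-one (dihydrofuran-3(2H)-one) | O=C1CCOC1 | starting material
8 | (2Z)-2-{[3-methoxy-4-(triisopropylsilyloxy)phenyl]methylidene}oxolan-3-one | O=C1CCO/C1=C\c2ccc(O[Si](C(C)C)(C(C)C)C(C)C)c(OC)c2 | intermediate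
9 | (2Z)-2-{[3-methoxy-4-(triisopropylsilyloxy)phenyl]methylidene}-3-(trimethylsilyloxy)-2,5-dihydrofuran | C[Si](C)(C)OC1=CCO/C1=C\c2ccc(O[Si](C(C)C)(C(C)C)C(C)C)c(OC)c2 | intermediate
10 | trimethylsilyl ether of 11 at the carbinol oxygen, (2Z,4R,7'R), not isolated | O=C1[C@@H]([C@@H](O[Si](C)(C)C)c2ccc(O[Si](C(C)C)(C(C)C)C(C)C)c(OC)c2)CO/C1=C\c3ccc(O[Si](C(C)C)(C(C)C)C(C)C)c(OC)c3 | intermediate
11 | (2Z,4R)-4-{(R)-hydroxy[3-methoxy-4-(triisopropylsilyloxy)phenyl]methyl}-2-{[3-methoxy-4-(triisopropylsilyloxy)phenyl]methylidene}oxolan-3-one (syn aldol) | O=C1[C@@H]([C@@H](O)c2ccc(O[Si](C(C)C)(C(C)C)C(C)C)c(OC)c2)CO/C1=C\c3ccc(O[Si](C(C)C)(C(C)C)C(C)C)c(OC)c3 | intermediate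
12 | (2Z,4R)-4-{(R)-(tert-butyldimethylsilyloxy)[3-methoxy-4-(triisopropylsilyloxy)phenyl]methyl}-2-{[3-methoxy-4-(triisopropylsilyloxy)phenyl]methylidene}oxolan-3-one | O=C1[C@@H]([C@@H](O[Si](C)(C)C(C)(C)C)c2ccc(O[Si](C(C)C)(C(C)C)C(C)C)c(OC)c2)CO/C1=C\c3ccc(O[Si](C(C)C)(C(C)C)C(C)C)c(OC)c3 | intermediate
13 | (4R)-4-{(R)-(tert-butyldimethylsilyloxy)[3-methoxy-4-(triisopropylsilyloxy)phenyl]methyl}-2-hydroxy-2-{[3-methoxy-4-(triisopropylsilyloxy)phenyl]methyl}oxolan-3-one (both C2 epimers, not isolated) | O=C1[C@@H]([C@@H](O[Si](C)(C)C(C)(C)C)c2ccc(O[Si](C(C)C)(C(C)C)C(C)C)c(OC)c2)COC1(O)Cc3ccc(O[Si](C(C)C)(C(C)C)C(C)C)c(OC)c3 | intermediate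
14 | (3S,4R)-4-{(R)-(tert-butyldimethylsilyloxy)[3-methoxy-4-(triisopropylsilyloxy)phenyl]methyl}-3-hydroxy-3-{[3-methoxy-4-(triisopropylsilyloxy)phenyl]methyl}oxolan-2-one | COc1cc(C[C@@]2(O)C(=O)OC[C@@H]2[C@@H](O[Si](C)(C)C(C)(C)C)c2ccc(O[Si](C(C)C)(C(C)C)C(C)C)c(OC)c2)ccc1O[Si](C(C)C)(C(C)C)C(C)C | intermediate
15 | (3S,4R)-3-hydroxy-4-[(R)-hydroxy(4-hydroxy-3-methoxyphenyl)methyl]-3-[(4-hydroxy-3-methoxyphenyl)methyl]oxolan-2-one | COc1cc(C[C@@]2(O)C(=O)OC[C@@H]2[C@@H](O)c2ccc(O)c(OC)c2)ccc1O | target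

**Totals**
Total step count: 9. Longest linear sequence: 9 steps (1 → 15; aldehyde 6 enters twice).

**Three steps most likely to fail**

Step 8 (new cascade). The α-peroxy ketone may fragment across C2–C3, C4 may epimerise before the shift, or the benzyl shift may be slow or poorly face-selective. The fallback uses known chemistry only, sets out from 12 and comes back at 14. Luche reduction of 12 (NaBH4, CeCl3·7H2O, MeOH, −40 °C) gives the allylic alcohol 4-[(R)-(tert-butyldimethylsilyloxy)(Ar)methyl]-2-(Ar-methylidene)oxolan-3-ol F5. Ozonolysis of its enol-ether double bond (O3, CH2Cl2/MeOH, −78 °C; Me2S) gives the α-hydroxy lactone 4-[(R)-(tert-butyldimethylsilyloxy)(Ar)methyl]-3-hydroxyoxolan-2-one F6 and returns one equivalent of 6. Aldehyde 6 is reduced (NaBH4, MeOH) to the benzyl alcohol Ar-methanol F7 and converted (PBr3, Et2O, 0 °C) into the benzyl bromide Ar-methyl bromide F8. The dianion of F6 (LiN(i-Pr)2, 2.2 equiv, THF/DMPU, −78 °C) is C-alkylated by F8 anti to the C4 side chain, giving 14 with the same C3 configuration.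

Step 6 (syn-selective asymmetric aldol). The electron-rich aldehyde and the dienol silane may give low conversion, low syn selectivity or low ee. The fallback sets out from 8 and comes back at 11. Enone 8 is deprotonated at C4 (LiN(i-Pr)2, THF, −78 °C), transmetalated with Cp2ZrCl2 and treated with 6; zirconium enolates give syn aldols irrespective of enolate geometry, so this yields the racemic syn aldol F3. Preparative chiral-phase supercritical-fluid chromatography separates 11 from its enantiomer (2Z,4S)-4-[(S)-hydroxy(Ar)methyl]-2-(Ar-methylidene)oxolan-3-one F4, at the cost of half the material.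

Step 4 (regioselective condensation). Condensation at C4 or at both α-carbons would compete. The fallback fixes the aryl carbon on C2 from the start, sets out from 6 and comes back at 8. Purchased 2,3-dihydrofuran is lithiated at C5 (t-BuLi, THF, −78 → 0 °C) and added to 6 to give the carbinol (4,5-dihydrofuran-2-yl)(Ar)methanol F1. A rhenium-oxo catalysed 1,3-transposition of the allylic alcohol (Ph3SiOReO3, 2 mol %, Et2O, 0 °C), driven by conjugation with the arene, gives (2Z)-2-(Ar-methylidene)oxolan-3-ol F2. Oxidation with MnO2 (CH2Cl2, 23 °C) gives 8.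

**Further compounds**
F1 | step 4 | (4,5-dihydrofuran-2-yl)[3-methoxy-4-(triisopropylsilyloxy)phenyl]methanol (racemic) | OC(C1=CCCO1)c2ccc(O[Si](C(C)C)(C(C)C)C(C)C)c(OC)c2
F2 | step 4 | (2Z)-2-{[3-methoxy-4-(triisopropylsilyloxy)phenyl]methylidene}oxolan-3-ol (racemic) | OC1CCO/C1=C\c2ccc(O[Si](C(C)C)(C(C)C)C(C)C)c(OC)c2
F3 | step 6 | racemic syn aldol (1:1 mixture of 11 and its enantiomer) | O=C1[C@@H]([C@@H](O)c2ccc(O[Si](C(C)C)(C(C)C)C(C)C)c(OC)c2)CO/C1=C\c3ccc(O[Si](C(C)C)(C(C)C)C(C)C)c(OC)c3.O=C1[C@H]([C@H](O)c2ccc(O[Si](C(C)C)(C(C)C)C(C)C)c(OC)c2)CO/C1=C\c3ccc(O[Si](C(C)C)(C(C)C)C(C)C)c(OC)c3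
F4 | step 6 | (2Z,4S)-4-{(S)-hydroxy[3-methoxy-4-(triisopropylsilyloxy)phenyl]methyl}-2-{[3-methoxy-4-(triisopropylsilyloxy)phenyl]methylidene}oxolan-3-one (enantiomer of 11) | O=C1[C@H]([C@H](O)c2ccc(O[Si](C(C)C)(C(C)C)C(C)C)c(OC)c2)CO/C1=C\c3ccc(O[Si](C(C)C)(C(C)C)C(C)C)c(OC)c3
F5 | step 8 | (2Z)-4-{(R)-(tert-butyldimethylsilyloxy)[3-methoxy-4-(triisopropylsilyloxy)phenyl]methyl}-2-{[3-methoxy-4-(triisopropylsilyloxy)phenyl]methylidene}oxolan-3-ol (C3 epimers; C4 and carbinol centre as in 12) | OC1[C@@H]([C@@H](O[Si](C)(C)C(C)(C)C)c2ccc(O[Si](C(C)C)(C(C)C)C(C)C)c(OC)c2)CO/C1=C\c3ccc(O[Si](C(C)C)(C(C)C)C(C)C)c(OC)c3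
F6 | step 8 | 4-{(R)-(tert-butyldimethylsilyloxy)[3-methoxy-4-(triisopropylsilyloxy)phenyl]methyl}-3-hydroxyoxolan-2-one (C3 epimers; C4 and carbinol centre as in 12) | OC1[C@@H]([C@@H](O[Si](C)(C)C(C)(C)C)c2ccc(O[Si](C(C)C)(C(C)C)C(C)C)c(OC)c2)COC1=O
F7 | step 8 | [3-methoxy-4-(triisopropylsilyloxy)phenyl]methanol | OCc1ccc(O[Si](C(C)C)(C(C)C)C(C)C)c(OC)c1
F8 | step 8 | 4-(bromomethyl)-2-methoxy-1-(triisopropylsilyloxy)benzene | BrCc1ccc(O[Si](C(C)C)(C(C)C)C(C)C)c(OC)c1
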